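The data were generated by integration for substances that don't exist, noise included.

No constant is given, so you read what you need from the two runs.

| setting | ash | birch | flask |
|---|---|---|---|
| electrophile | 0.10 M | 0.15 M | 0.10 M |
| nucleophile | 0.080 M | 0.080 M | 0.0800 M |
| free base | 0.030 M | 0.030 M | 0.0300 M |
| temperature | 60 °C | 45 °C | 60 °C |
| remark | the very flask that is asked about, followed so far | run made earlier |  |
| time |  |  | 3.0 h |

| run | time / min | target / % | electrophile / % |
|---|---|---|---|
| ash | 6.00 | 7.0 | 47.5 |
| ash | 15.0 | 14.3 | 43.5 |
| ash | 30.0 | 20.7 | 39.4 |
| ash | 50.0 | 26.7 | 34.4 |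
| ash | 60.0 | 27.7 | 33.4 |
| ash | 80.0 | 29.8 | 29.8 |
| ash | 120 | 31.1 | 25.0 |
| birch | 6.00 | 4.5 | 69.4 |
| birch | 12.0 | 7.0 | 64.4 |
| birch | 15.0 | 8.0 | 62.3 |
| birch | 25.0 | 11.9 | 61.3 |
| birch | 30.0 | 13.0 | 59.5 |
| birch | 40.0 | 15.3 | 57.3 |

(readings scatter by 0.5 percentage points)

- target, in percent of the electrophile first charged, at 3.0 h
- which option adds most target ("none" when 2 percentage points or less is all one gets) (teal / grey / red / ochre / green / none)
- target present, with what was taken out counted in, in percent of the electrophile first charged, after grey
- target present, with what was taken out counted in, in percent of the electrophile first charged, after ochre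

- teal: at 3.0 h take out 90 % of the target then present, then wait 6.0 h
- grey: at 3.0 h add free base, 100 % of the amount charged, then wait 6.0 h
- red: at 3.0 h add free base, 100 % of the amount charged, then wait 6.0 h
- ochre: at 3.0 h raise the temperature by 20 K, then wait 6.0 h
- green: change nothing and wait 6.0 h more

- target that was removed still counts
- the earlier runs were read with a standard deviation of 0.5 percentage points
- additions bring no volume worth counting

In the ash run, at 6.00 min, target and electrophile leave an unseen share of 45.5 %, which is 0.958 times the electrophile then present. Birch reads 0.376 at its own temperature and charge, so you take the ratio from ash.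

But the unseen share doesn't follow electrophile down. Suppose the early part keeps that ratio, and call the rest the lost share: the charge, less target, less electrophile times one plus the ratio. In the ash run it climbs from 2.16 % at 30.0 min to 20.0 % at 120 min.

Suppose it grows with c(electrophile)·c(target), target being the intermediate of a consecutive reaction. Replace that product, in fractions of the charge, by its mean over the last five ash readings, 0.0865. The last reading stands at 0.899 of that mean, so the curve is flat enough. The wear constant, the lost share gained per minute per unit of the product, reads 0.0229 min⁻¹.

If target and electrophile leave in pairs, half the lost share is target. Between 80.0 min and 120 min in the ash run, target then loses 3.8 percentage points, more than its net rise of 1.3 points. So I read the plateau as a balance, hold target in the flask at 3.0 h near 31.1 %, and choose teal, which cuts the product. Watch the lost share.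

The forecast stands near my figure for target at 31.3 %, but differs in its choice, grey, with 49 % after grey and 32 % after ochre, on the ground “This is a stoichiometric limit, not equilibrium or product inhibition.”

    acid set free + free base ⇌ salt of the base (K = 470 L mol⁻¹, k = 0.0670 L mol⁻¹ s⁻¹, Ea = 70.0 kJ mol⁻¹, ΔH = 17.0 kJ mol⁻¹)
    electrophile ⇌ dormant form (K = 0.940, k = 0.00890 s⁻¹, Ea = 93.0 kJ mol⁻¹, ΔH = 45.0 kJ mol⁻¹)
    electrophile + nucleophile → acid set free + target (k = 0.00490 L mol⁻¹ s⁻¹, Ea = 53.0 kJ mol⁻¹)
    nucleophile + acid set free ⇌ protonated nucleophile, settled at all times (K = 590 L mol⁻¹, ΔH = −34.0 kJ mol⁻¹)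
    electrophile + target → side product (k = 0.00170 L mol⁻¹ s⁻¹, Ea = 87.0 kJ mol⁻¹)
    (constants at 60 °C)

The flask gives 31.6 %; teal adds 5.8 points, while grey changes target by −1.6 points, reaching 30.1 %, and ochre reaches 19.0 %. In the flask, each step taken net, target is made 5.04 times as fast as it is used up at 31.2 min, and 0.921 times at 180 min. Carried from 120 min to 3.0 h, the wear constant puts the lost share at 29.8 %; the side product, whose percentage counts two, stands at 28.0 %.

In the flask left until 5.0 h, with electrophile 14.8 % and target 30.0 % at its end, the constant adds 15 points, giving 43.0 %. The computed side product is 41.3 %.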